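The earlier runs and the new flask stem from a simulated flask for substances that don't exist.

Eta cannot use up its starting complex, because a complex lost takes more incoming ligand than eta has for it: in the green run, by 40.0 min, each one lost had drawn 1.50 ligands (one per complex with one exchanged, two per complex with two exchanged and, I assume, two per side product), and eta charges 0.800 per complex.

| flask | starting complex | incoming ligand | remark | time |
|---|---|---|---|---|
| green | 0.060 M | 0.065 M (fed, over 6.0 min) | run made earlier; the fed solution adds 0.20 times the starting volume |  |
| teal | 0.060 M | 0.18 M (fed, over 6.0 min) | run made earlier; the fed solution adds 0.20 times the starting volume |  |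
| eta | 0.060 M | 0.0480 M (fed, over 6.0 min) | the fed solution adds 0.20 times the starting volume | 80 min |
| alpha | 0.060 M | 0.120 M (fed, over 6.0 min) | the fed solution adds 0.20 times the starting volume | 80 min |

| run | time / min | complex with two exchanged / % | side product / % | complex with one exchanged / % | starting complex / % |
|---|---|---|---|---|---|
| green | 3.00 | 0.9 | 0 | 1.8 | 95.3 |
| green | 8.00 | 4.8 | 1.0 | 9.8 | 85.1 |
| green | 15.0 | 9.7 | 2.8 | 16.8 | 73.2 |
| green | 40.0 | 13.2 | 12.1 | 24.8 | 49.8 |
| teal | 5.00 | 7.2 | 0.2 | 11.2 | 83.3 |
| teal | 15.0 | 31.2 | 9.1 | 18.9 | 41.5 |
| teal | 25.0 | 27.9 | 26.5 | 22.5 | 22.5 |
| teal | 40.0 | 21.3 | 47.6 | 19.7 | 10.9 |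

(each reading ± 1 percentage point)

- which of these there is most of at the end, counted by the starting complex in it, eta (complex with two exchanged / side product / starting complex / complex with one exchanged)
- which of these there is most of at the end, counted by the starting complex in it, alpha (complex with two exchanged / side product / starting complex / complex with one exchanged)
- amount of the one of these that there is most of at the end, in percent of the starting complex charged, eta
- amount of the one of these that there is most of at the end, in percent of the starting complex charged, alpha

- charges are per starting volume, the dose included; the dosed solution carries all of it

I take the rate at which starting complex is lost as a constant times two factors, what is left of the complex and what is left of the ligand. Green between 8.00 min and 15.0 min reads as 0.0279 min⁻¹. So with the whole charge in, as if at once, eta starts by losing 0.0223 min⁻¹ of its complex and alpha 0.0558 min⁻¹.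

Both factors then brake. Compare them by the draw, the share of the ligand charge lost per share of the complex charge lost: 1.88 for eta and 0.751 for alpha, or, with teal's 1.77 ligands per complex, 0.884 for alpha. The crossing is a draw of one: eta lies above it, so its ligand is the limiting reagent, and alpha lies below.

With 0.5 of the complex lost, the ligand factor is 0.0613 in eta and 0.625 in alpha, so the rates stand at 0.0306 and 0.312 of their starts. Eta's ligand factor reaches zero with 46.7 % of the complex left, so I expect starting complex on top in eta, just above that floor. Alpha's ligand factor stays above zero at that point, and teal, charged with more ligand than alpha, held 47.6 % side product at 40.0 min, so I expect side product on top in alpha, without a figure.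

The forecast, saying of eta “ligand starves”, gives starting complex at 48 % for eta and side product at 52 % for alpha.

The flasks give starting complex at 50.1 % in eta and side product at 57.5 % in alpha, 5.5 percentage points above the forecast.

    starting complex + incoming ligand ⇌ leaving ligand + complex with one exchanged (K = 48.0, k = 0.620 M⁻¹ min⁻¹)
    complex with one exchanged + incoming ligand ⇌ leaving ligand + complex with two exchanged (K = 1.10, k = 3.20 M⁻¹ min⁻¹)
    leaving ligand + complex with two exchanged → side product (k = 1.10 M⁻¹ min⁻¹)

Neither flask is at rest after 80 min. Their draws stand at 1.76 for eta and 0.880 for alpha, on the reckoned sides of one. Ten times the time brings eta's starting complex to 47.0 %, level with the floor, while its side product goes from 15.2 % to 26.5 %. Alpha's side product reaches 96.3 % in that time. The flask holds what the forecast's number does not: leaving ligand, 0.0480 M in alpha at 80 min, which the equations send into side product.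

The neighbour with alpha's ligand and 0.15 M of starting complex has a draw of 1.88, so starting complex should stay on top near 46.7 %. It gives starting complex at 44.7 %, with 1.64 % of its ligand left.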